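All runs are simulated from invented constants; scatter was added.

The charge of Z is an invariant: free Z, L, D and the further Z held in G always add up to it. So D, as a fraction of the J charged, stays under the charge of Z over the charge of J, the ceiling 60.0% for oak and birch, with Z the limiting reagent.

all flasks: J 2.3 M
- dawn: Z 0.69 M; temperature −12 °C; run made earlier
- noon: Z 0.69 M; temperature 4 °C; run made earlier
- oak: Z 1.38 M; temperature −20 °C; time 3.0 min
- birch: Z 1.38 M; temperature 10 °C; time 3.0 min

But dawn and noon held half that Z, so their ceiling is 30.0%.

| run | time / s | D / % |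
|---|---|---|
| dawn | 20.0 | 3 |
| dawn | 40.0 | 5 |
| dawn | 50.0 | 11 |
| dawn | 80.0 | 14 |
| dawn | 90.0 | 11 |
| dawn | 120 | 14 |
| noon | 10.0 | 10 |
| noon | 12.0 | 15 |
| noon | 15.0 | 13 |
| noon | 25.0 | 19 |
| noon | 30.0 | 21 |
| noon | 40.0 | 20 |

(each reading ± 2 percentage points)

- in percentages every species weighs as the J in it: one Q counts as two
- for D the G are counted in
- candidate steps: J <-> X; Z + X -> D; Z + D <-> G; 2 J -> Q; Z <-> L

Dawn's last reading, at 120 s, fills a share 0.467 of its ceiling and noon's, at 40.0 s, a share 0.667, but these are scattered readings at different times, so they show no level of either run. As my own reckoning, which takes these shares as levels, a straight line through them against temperature gives 0.367 for oak and 0.742 for birch.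

But a level takes time. A rate proportional to what is missing integrates to a missing part that halves in each equal stretch, the half-rise time. Noon's reading stands at half its last one by 10.0 s, and dawn's readings cross half their last one near 45.0 s. Oak lies half a temperature step below dawn, which gives about 95.5 s, so oak completes 0.729 of its rise. Birch has a half-rise time of about 5.69 s, so this reckoning counts it as finished. This reckoning gives 16.0% for oak and 44.5% for birch.

- the flask that comes out highest in amount of D, in percent of the J charged, or "all alike" when all lie within 1.5 percentage points (oak / birch / all alike)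
- D at the end, in percent of the J charged, oak
- D at the end, in percent of the J charged, birch

The forecast names birch, with 23% for oak (15% to 32%) and 43% for birch (33% to 54%), holding that “Doubling Z roughly doubles the plateau”. It stands above my reckoning for oak and below it for birch.

The flasks give 17.6% in oak and 56.6% in birch, so birch comes out highest.

    J ⇌ X (K = 1.20, k = 0.00410 s⁻¹, Ea = 80.0 kJ mol⁻¹, ΔH = −2.00 kJ mol⁻¹)
    Z + X → D (k = 0.0120 L mol⁻¹ s⁻¹, Ea = 57.0 kJ mol⁻¹)
    Z + D ⇌ G, settled at all times (K = 0.630 L mol⁻¹, ΔH = −13.0 kJ mol⁻¹)
    2 J → Q (k = 0.00230 L mol⁻¹ s⁻¹, Ea = 47.0 kJ mol⁻¹)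
    Z ⇌ L (K = 1.40, k = 0.00240 s⁻¹, Ea = 70.0 kJ mol⁻¹, ΔH = −6.00 kJ mol⁻¹)
    (constants at −20 °C)

Birch fills a share 0.943 of its ceiling and oak a share 0.293, while oak's free Z still counts 23.7% of the J charged and its L 14.3%. At 0.832 min in oak, Z enters the step with X to D 1.1 times as fast as it enters the forward step to L. A neighbour of oak, with the same charges at −5 °C, has the same ceiling and gives 42.4%, a share of 0.707.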